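Free catalyst opens the substrate as it is fed, and second catalyst with partner then turn the open intermediate into product.

all flasks: substrate 20 mM (fed, over 1.5 h); second catalyst 0.50 mM
- Tuesday's: partner 50 mM; free catalyst 0.40 mM; run made earlier; the fed solution adds 0.20 times the starting volume
- Friday's: partner 50 mM; free catalyst 6.7 mM; run made earlier; the fed solution adds 0.20 times the starting volume
- north-east: partner 50.0 mM; free catalyst 0.30 mM; the fed solution adds 0.20 times the starting volume; time 1.5 h
- south-west: partner 50.0 mM; free catalyst 0.60 mM; the fed solution adds 0.20 times the starting volume; time 1.5 h
- east: partner 50.0 mM; free catalyst 1.5 mM; the fed solution adds 0.20 times the starting volume; time 1.5 h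
- south-east: partner 50.0 mM; free catalyst 2.5 mM; the fed solution adds 0.20 times the starting volume; time 1.5 h
- north-west: partner 50.0 mM; free catalyst 5.0 mM; the fed solution adds 0.20 times the starting volume; time 1.5 h

| run | time / min | product / % | substrate / % |
|---|---|---|---|
| Tuesday's | 4.00 | 0 | 4.7 |
| Tuesday's | 6.00 | 0 | 6.7 |
| Tuesday's | 10.0 | 0 | 10.5 |
| Tuesday's | 15.0 | 0.8 | 14.8 |
| Tuesday's | 25.0 | 0 | 23.5 |
| Tuesday's | 50.0 | 1.4 | 39.6 |
| Friday's | 8.00 | 0.6 | 4.2 |
| Friday's | 15.0 | 0 | 4.7 |
| Friday's | 25.0 | 0.7 | 4.6 |
| Friday's | 30.0 | 1.2 | 5.2 |
| Friday's | 40.0 | 2.5 | 5.3 |
| Friday's | 50.0 | 4.3 | 4.6 |

(each reading ± 0.5 percentage points)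

- percentages count the substrate that a species holds: one idle adduct counts as two
- product is meant together with its idle adduct
- every charge counts on the volume at the start, and the solution that is fed holds the whole dose
- the analysis behind the earlier runs scatters by 0.5 percentage points, standard deviation
- steps that have been proposed: substrate + free catalyst -> free catalyst + open intermediate; substrate + product <-> idle adduct; partner + catalyst intermediate -> second catalyst + product; second catalyst + open intermediate <-> catalyst intermediate
- percentages count the whole charge, also what has not yet gone in
- in an amount of product, one idle adduct counts as one product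
- "hardly changes" means that all values lie within two and a half points (for a concentration: within two and a half percent of the largest)

* amount of product at the end, in percent of the substrate charged for north-east, south-west, east, south-east, north-west, in this order
* how that number moves from the first to the last of them (falls all the way / rises, then falls / hardly changes / rises all the way / falls, then rises)

A fed substrate molecule faces two waits: first for opening, then, once open, for the product step. Friday's flask shows the first wait. From 15.0 min on, its substrate readings stay level near 4.88 % of the charge, while the feed rate, as a fraction of the charge, is 0.0111 min⁻¹. So opening, pseudo-first-order in substrate, removes what the pump brings. Feed rate over level and over free catalyst charged gives, as a reading, the opening constant 0.0340 mM⁻¹ min⁻¹. Its inverse, divided by a flask's free catalyst charge, is that flask's opening time τ.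

With dosing time T and τ held constant, the substrate share at time t during dosing is (τ/T)(1 − e^(−t/τ)). Tuesday's flask tests this: its opening time is 73.6 min. The rule gives 40.3 % at 50.0 min, and the reading is 39.6 %.

The second wait is also read on Friday's flask, where τ is 4.39 min. Its last 3 product readings, set against the open share summed over time, give as a reading a product chance of 0.00355 min⁻¹ for an open molecule.

At the end of dosing, the open time per charged molecule is W = T/2 − τ + (τ·τ/T)(1 − e^(−T/τ)). North-east has τ = 98.1 min and W = 11.1 min. North-west has τ = 5.89 min and W = 39.5 min, which is longer. Product is then 3.94 % and 14.0 %.

The weak link is the constant chance. Friday's average open minute fell at 1.07 times the starting volume, but a full dosing's falls at 1.13, a larger volume. If partner and second catalyst both thin with volume, the chance is multiplied by 0.898. The reckoned north-east and north-west values become 3.54 % and 12.6 %.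

The forecast gives 3.5 %, 5.8 %, 9 %, 10.5 % and 12 %, a row that rises all the way: “More free catalyst always gives more, with diminishing returns”. Its north-west value stands below the reckoning here.

The flasks give 4.55 %, 6.68 %, 9.31 %, 10.4 % and 11.4 %, so the row rises all the way.

    substrate + free catalyst → free catalyst + open intermediate (k = 2200 M⁻¹ h⁻¹)
    substrate + product ⇌ idle adduct, settled at all times (K = 150 M⁻¹)
    partner + catalyst intermediate → second catalyst + product (k = 180 M⁻¹ h⁻¹)
    second catalyst + open intermediate ⇌ catalyst intermediate (K = 180 M⁻¹, k = 2900 M⁻¹ h⁻¹)

At the end of north-west, catalyst intermediate holds 61.7 % of the second catalyst charged, and product stands at 11.4 %, below the reforged 12.6 %. In south-east, the opening constant gives an opening time of 11.8 min, and the substrate rule then leaves 13.1 % of the charge at the end of dosing. The south-east flask holds 13.6 %.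

The numbers in the tables were generated by integration with made-up constants; the scatter is artificial.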